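The earlier runs and the new flask stem from a simulated flask for substances that don't exist; scatter was added.

**The reading moment.** I read the flask at the moment when 30% of the substrate has gone, and I ask how strongly the rate of making target at that moment answers to the reagent charged.

| setting | west | flask |
|---|---|---|
| substrate | 2 M | 2.0 M |
| reagent | 1.8 M | 1.20 M |
| free catalyst | 1.7 mM | 1.7 mM |
| added ligand | 0.94 mM | 0.94 mM |
| remark | run made earlier |  |

- west (time / min: target / %, substrate / %): 5.00: 7.4, 93.6; 15.0: 20.9, 79.0; 25.0: 32.1, 66.8; 40.0: 48.4, 52.5; 60.0: 60.5, 37.0; 80.0: 72.7, 29.8

(each reading ± 1 percentage point)

- no earlier run changes the charge of reagent; that part of a forecast is a guess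

- apparent order in reagent when 30% of the substrate are converted (percent change of the rate of making target for one percent more reagent charged)

**The ledger.** I assume that one mole of reagent goes into each mole of target, although no west reading shows the reagent, and on that assumption the reagent is the limiting reagent of the flask, with 1.20 M charged, less than the 2.0 M of substrate. The first entry is the catalyst, which holds 0.142% of the reagent charge if each catalyst takes one reagent, so I leave it out. The second entry is the target, which has taken 0.600 M at the reading moment, and that leaves c(reagent) = 0.600 M. The books close at a conversion of 60.0%, with 0.800 M of substrate left.

**The gearing.** The amount used at the reading moment follows from the conversion and not from the charge, so one percent more charged lands entirely on what is left. I call the charge of reagent over the reagent left at the reading moment the gearing, here 2.00. If the substrate and the forms of the catalyst at the reading moment stay as they are, the apparent order is the gearing times the local order, which is the percent change of the rate for one percent more reagent present. On the same assumption reagent and substrate fall together in the west run, so I do not trust those readings to separate the local order, and I commit to 0.5, the middle between zero and first order, which gives 1.00.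

**The forecast.** The forecast says 0.15, below my figure, and holds the reaction “close to zero order in reagent”.

**The result.** The simulation gives 0.94, from these steps:

    substrate + catalyst intermediate A → catalyst intermediate B (k = 0.360 L mol⁻¹ s⁻¹)
    free catalyst → spent catalyst (k = 1.00 × 10⁻⁴ s⁻¹)
    catalyst intermediate B → free catalyst + target (k = 1.50 s⁻¹)
    free catalyst + added ligand ⇌ idle complex, settled at all times (K = 3300 L mol⁻¹)
    reagent + free catalyst → catalyst intermediate A (k = 1.30 L mol⁻¹ s⁻¹)

**One reason.** Divided by the gearing 2.00, the 0.94 of this flask stands for a local order of about 0.470, if the rule holds here. The parking of free catalyst with added ligand as idle complex raises the apparent order, since the same flask without that parking gives 0.70. In the run with 2.40 M of reagent charged, the gearing falls to 1.33, and the time to the same conversion changes by a factor of 0.744.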